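**Retrosynthetic overview**
1. A-ring piece: acetophenone 1 → iodide 2 → methoxy ketone 3 → aryl glyoxal 4. The 8-OMe is placed next to the one free OH that becomes O1, and the future C3 is raised to the aldehyde level.
2. B-ring piece: 5 → 6 → 7 (2,4-demethylation, then benzyl protection; the 5'-OMe is kept).
3. Key disconnection C2–C3, a 1,2-dioxygenated bond: the acyl anion (Breslow intermediate) of 7 adds to the formyl carbon of 4 to give α-hydroxy-1,3-diketone 8.
4. Rings A and B are bought intact; the pyranone C ring is the only ring formed, by O1–C2 cyclodehydration 8 → flavonol 9, then 3-O-methylation → 10 in the same flask.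
5. Global debenzylation 10 → 11 (target).

Assumption: the target is a planar, achiral flavone with no stereocentre, so no stereocontrol is needed; the one transient stereocentre (in 8) forms racemic and is destroyed on dehydration.

**Step 1**
Reactants: 1 1-[2,4-bis(benzyloxy)-6-hydroxyphenyl]ethan-1-one
Product: 2 1-[4,6-bis(benzyloxy)-2-hydroxy-3-iodophenyl]ethan-1-one
Conditions: BnMe3N+ ICl2− (1.05 equiv), NaHCO3, CH2Cl2/MeOH, rt
Reagents that add atoms: benzyltrimethylammonium dichloroiodate, C[N+](C)(C)Cc1ccccc1.Cl[I-]Cl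
Why: Electrophilic aromatic iodination of the phenol goes ortho to the free chelated hydroxyl (C-3), because the only other open ring position (C-5) is shielded by two flanking benzyloxy groups; no stereocentre is formed.

**Step 2**
Reactants: 2 1-[4,6-bis(benzyloxy)-2-hydroxy-3-iodophenyl]ethan-1-one
Product: 3 1-[4,6-bis(benzyloxy)-2-hydroxy-3-methoxyphenyl]ethan-1-one
Conditions: NaOMe (5 equiv), CuBr (0.3 equiv), DMF/MeOH, 110 °C
Reagents that add atoms: sodium methoxide, [Na+].[O-]C
Why: Copper-catalysed Ullmann-type methoxylation of an aryl iodide flanked by a phenoxide, as in the classical halophenol to methoxyphenol conversions; benzyl ethers and the phenoxide-deactivated methyl ketone are inert.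

**Step 3**
Reactants: 3 1-[4,6-bis(benzyloxy)-2-hydroxy-3-methoxyphenyl]ethan-1-one
Product: 4 2-[4,6-bis(benzyloxy)-2-hydroxy-3-methoxyphenyl]-2-oxoacetaldehyde
Conditions: SeO2 (1.2 equiv), 1,4-dioxane/H2O (30:1), 90 °C; product dried azeotropically (it sits as hydrate/ring lactol)
Reagents that add atoms: selenium dioxide, O=[Se]=O
Why: Riley oxidation of the enolisable acetyl CH3 of an aryl methyl ketone gives the aryl glyoxal, and benzyl and methyl ethers are untouched.

**Step 4**
Reactants: 5 2,4,5-trimethoxybenzaldehyde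
Product: 6 2,4-dihydroxy-5-methoxybenzaldehyde
Conditions: AlCl3 (4 equiv), CH2Cl2, 0 °C → rt; 1 M HCl
Reagents that add atoms: none
Why: Carbonyl-directed Lewis-acid ether cleavage, in which AlCl3 bound to the formyl oxygen removes the chelated ortho methyl and the conjugatively activated para methyl while the meta 5-OMe is not activated.

**Step 5**
Reactants: 6 2,4-dihydroxy-5-methoxybenzaldehyde
Product: 7 2,4-bis(benzyloxy)-5-methoxybenzaldehyde
Conditions: BnBr (2.3 equiv), K2CO3, DMF, 60 °C
Reagents that add atoms: benzyl bromide, BrCc1ccccc1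
Why: Williamson ether synthesis on both phenols, with warm DMF needed to alkylate the chelated 2-OH.

**Step 6**
Reactants: 4 2-[4,6-bis(benzyloxy)-2-hydroxy-3-methoxyphenyl]-2-oxoacetaldehyde; 7 2,4-bis(benzyloxy)-5-methoxybenzaldehyde
Product: 10 5,7-bis(benzyloxy)-2-[2,4-bis(benzyloxy)-5-methoxyphenyl]-3,8-dimethoxy-4H-chromen-4-one, via 2-hydroxy-1,3-diketone 8 (not isolated), via flavonol 9 (not isolated)
Conditions: 7 (1.3 equiv), 2-C6F5-6,7-dihydro-5H-pyrrolo[2,1-c][1,2,4]triazolium BF4 (15 mol %), i-Pr2NEt (1.2 equiv), 4 Å MS, THF, N2, rt, slow addition of 4; then K2CO3 (3 equiv), DMF, 60 °C; then MeI (3 equiv), rt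
Reagents that add atoms: iodomethane, CI
Why: Proposed new method: the carbene adds to the formyl group of 7 to give a Breslow enaminol (acyl anion at the future C-2) that attacks the much more electrophilic aldehyde carbon of glyoxal 4, which is held at low concentration by its lactol equilibrium and slow addition and so acts as acceptor, joining two former formyl carbons as the C2–C3 bond (chemoselective NHC cross-benzoin; closest known type is carbene-catalysed cross-benzoin of aldehydes with activated carbonyl acceptors such as α-keto esters, and if the carbene engages 4 first the regioisomeric α-ketol is a tautomer of 8 through the common enediol), after which the known base-mediated hemiketalisation and E1cB dehydration of a 2-hydroxy-1-(2-hydroxyaryl)-1,3-dione gives flavonolate 9 (erasing the racemic carbinol centre of 8) and Williamson methylation of its only free hydroxyl gives 10.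

**Step 7**
Reactants: 10 5,7-bis(benzyloxy)-2-[2,4-bis(benzyloxy)-5-methoxyphenyl]-3,8-dimethoxy-4H-chromen-4-one
Product: 11 5,7-dihydroxy-2-(2,4-dihydroxy-5-methoxyphenyl)-3,8-dimethoxy-4H-chromen-4-one
Conditions: H2 (1 atm), 10% Pd/C, EtOAc/MeOH (1:1), rt
Reagents that add atoms: none
Why: Catalytic hydrogenolysis cleaves the four benzyl aryl ethers while the methyl ethers and the flavone core are inert under these conditions; the product has no stereocentre.

**Compound list**
1 | 1-[2,4-bis(benzyloxy)-6-hydroxyphenyl]ethan-1-one | CC(=O)c1c(O)cc(OCc2ccccc2)cc1OCc1ccccc1 | starting material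
2 | 1-[4,6-bis(benzyloxy)-2-hydroxy-3-iodophenyl]ethan-1-one | CC(=O)c1c(O)c(I)c(OCc2ccccc2)cc1OCc1ccccc1 | intermediate
3 | 1-[4,6-bis(benzyloxy)-2-hydroxy-3-methoxyphenyl]ethan-1-one | CC(=O)c1c(O)c(OC)c(OCc2ccccc2)cc1OCc1ccccc1 | intermediate
4 | 2-[4,6-bis(benzyloxy)-2-hydroxy-3-methoxyphenyl]-2-oxoacetaldehyde (drawn as the open keto-aldehyde) | O=CC(=O)c1c(O)c(OC)c(OCc2ccccc2)cc1OCc1ccccc1 | intermediate
5 | 2,4,5-trimethoxybenzaldehyde | COc1cc(OC)c(C=O)cc1OC | starting material
6 | 2,4-dihydroxy-5-methoxybenzaldehyde | COc1cc(C=O)c(O)cc1O | intermediate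
7 | 2,4-bis(benzyloxy)-5-methoxybenzaldehyde | COc1cc(C=O)c(OCc2ccccc2)cc1OCc1ccccc1 | intermediate
8 | 1-[4,6-bis(benzyloxy)-2-hydroxy-3-methoxyphenyl]-3-[2,4-bis(benzyloxy)-5-methoxyphenyl]-2-hydroxypropane-1,3-dione (racemic, formed in the flask) | COc1cc(C(=O)C(O)C(=O)c2c(O)c(OC)c(OCc3ccccc3)cc2OCc2ccccc2)c(OCc2ccccc2)cc1OCc1ccccc1 | intermediate
9 | 5,7-bis(benzyloxy)-2-[2,4-bis(benzyloxy)-5-methoxyphenyl]-3-hydroxy-8-methoxy-4H-chromen-4-one (formed in the flask) | COc1cc(-c2oc3c(OC)c(OCc4ccccc4)cc(OCc4ccccc4)c3c(=O)c2O)c(OCc2ccccc2)cc1OCc1ccccc1 | intermediate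
10 | 5,7-bis(benzyloxy)-2-[2,4-bis(benzyloxy)-5-methoxyphenyl]-3,8-dimethoxy-4H-chromen-4-one | COc1cc(-c2oc3c(OC)c(OCc4ccccc4)cc(OCc4ccccc4)c3c(=O)c2OC)c(OCc2ccccc2)cc1OCc1ccccc1 | intermediate
11 | 5,7-dihydroxy-2-(2,4-dihydroxy-5-methoxyphenyl)-3,8-dimethoxy-4H-chromen-4-one (5,7,2',4'-tetrahydroxy-3,8,5'-trimethoxyflavone) | COc1cc(-c2oc3c(OC)c(O)cc(O)c3c(=O)c2OC)c(O)cc1O | target

**Totals and risks**
Total step count: 7. Longest linear sequence: 5 steps (1, 2, 3, 6, 7).

The three steps most likely to fail: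

Step 6 (key union). The risks are a Cannizzaro-type hydride shift of the lactol form of 4 under base, homo-benzoin of 7, and base cleavage of 8 before it cyclises. The fallback swaps the catalytic carbene for a stoichiometric Corey–Seebach acyl anion and sets out from 7. Propane-1,3-dithiol and BF3·OEt2 convert 7 into 2-[2,4-bis(benzyloxy)-5-methoxyphenyl]-1,3-dithiane F1. Lithiation (n-BuLi, THF, −78 °C) and addition of 4 (0.45 equiv, the first equivalent of anion being spent on its phenol/lactol OH) give the carbinol 1-[4,6-bis(benzyloxy)-2-hydroxy-3-methoxyphenyl]-2-{2-[2,4-bis(benzyloxy)-5-methoxyphenyl]-1,3-dithian-2-yl}-2-hydroxyethan-1-one F2. Alkylative hydrolysis (MeI, CaCO3, aqueous MeCN) unmasks the ketone and the route is rejoined at 8, which is cyclised and methylated as in step 6.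

Step 1 (regiochemistry of iodination, C-3 versus C-5). The fallback sets out from 1 and fixes the position by chelation. Ortho-formylation through the magnesium phenoxide (MgCl2, Et3N, paraformaldehyde, MeCN, reflux) gives 3-acetyl-4,6-bis(benzyloxy)-2-hydroxybenzaldehyde F3. Dakin oxidation (H2O2, NaOH, THF/H2O, 0 °C) gives the catechol 1-[4,6-bis(benzyloxy)-2,3-dihydroxyphenyl]ethan-1-one F4. Dianion formation (NaH, 2.2 equiv, DMF) and MeI (1.0 equiv) methylate the non-chelated 3-oxide, and the route is rejoined at 3, bypassing steps 1 and 2.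

Step 3 (SeO2 oxidation of an electron-rich hydroxy ketone; over-oxidation or poor recovery of the glyoxal). The fallback sets out from 3 and reaches the same oxidation level by C-nitrosation. Isoamyl nitrite and NaOEt in EtOH at 0 °C give (E)-1-[4,6-bis(benzyloxy)-2-hydroxy-3-methoxyphenyl]-2-(hydroxyimino)ethan-1-one F5. Trans-oximation with aqueous formaldehyde and HCl in THF releases the keto-aldehyde, and the route is rejoined at 4.

**Further compounds**
F1 | step 6 | 2-[2,4-bis(benzyloxy)-5-methoxyphenyl]-1,3-dithiane | COc1cc(C2SCCCS2)c(OCc2ccccc2)cc1OCc1ccccc1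
F2 | step 6 | 1-[4,6-bis(benzyloxy)-2-hydroxy-3-methoxyphenyl]-2-{2-[2,4-bis(benzyloxy)-5-methoxyphenyl]-1,3-dithian-2-yl}-2-hydroxyethan-1-one (racemic) | COc1cc(C2(SCCCS2)C(O)C(=O)c2c(O)c(OC)c(OCc3ccccc3)cc2OCc2ccccc2)c(OCc2ccccc2)cc1OCc1ccccc1
F3 | step 1 | 3-acetyl-4,6-bis(benzyloxy)-2-hydroxybenzaldehyde | CC(=O)c1c(O)c(C=O)c(OCc2ccccc2)cc1OCc1ccccc1
F4 | step 1 | 1-[4,6-bis(benzyloxy)-2,3-dihydroxyphenyl]ethan-1-one | CC(=O)c1c(O)c(O)c(OCc2ccccc2)cc1OCc1ccccc1
F5 | step 3 | (E)-1-[4,6-bis(benzyloxy)-2-hydroxy-3-methoxyphenyl]-2-(hydroxyimino)ethan-1-one | O/N=C/C(=O)c1c(O)c(OC)c(OCc2ccccc2)cc1OCc1ccccc1
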